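Numbering: lactone O1, C2(=O), C3, C4, C5, exocyclic C6. Ring A is the 4-hydroxyphenyl group on C4 and ring B is the 3-bromo-4-methoxyphenyl group on C6.
Cuts: first the two silicon masks (O–Si on ring A and a C3–Si placeholder), then C6–C5, C5–C4, C3–C2 and O1–C2 in a single operation, and last the ring A–alkyne bond.
Enabling feature: C6–C5–C4=C3–C2 is one unbranched chain. C5 and C2 are at the carbonyl oxidation level, so each can come from one CO. C4=C3 is a former alkyne carrying ring A, and C6 is a benzylic CH of ring B.
Forward: ring A is silylated and alkynylated. The only new ring, the butenolide, is then assembled on cobalt from benzyl bromide, alkyne and two CO, and fluoride finally frees C3–H and the phenol.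
Stereochemistry: there is no stereocentre. The sole element is the Z C5=C6 alkene, set when base releases the lactone from cobalt with ring B turned away from ring A.

Key step: step 3

Assumption: the ring B benzyl bromide is taken as a catalogue compound and used from a fresh bottle, because p-alkoxybenzyl bromides age on storage. NaCo(CO)4 is made from Co2(CO)8 just before use.

Step 1
Reactants: 1 4-iodophenol
Product: 2 tert-butyl(4-iodophenoxy)dimethylsilane
Conditions: TBSCl, imidazole, DMF, 23 °C
Reagents that add atoms: tert-butyldimethylsilyl chloride (TBSCl), CC(C)(C)[Si](C)(C)Cl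
Why: Imidazole-promoted O-silylation of a phenol (silyl ether protection) leaves the aryl iodide alone and masks the acidic OH that would otherwise consume acylcobalt and amine in step 3.

Step 2
Reactants: 2 tert-butyl(4-iodophenoxy)dimethylsilane; 3 ethynyltrimethylsilane
Product: 4 tert-butyldimethyl{4-[(trimethylsilyl)ethynyl]phenoxy}silane
Conditions: PdCl2(PPh3)2 (2 mol %), CuI (4 mol %), Et3N, THF, 23 °C
Reagents that add atoms: none
Why: Sonogashira coupling of an aryl iodide with a terminal alkyne runs at room temperature, where both the aryl silyl ether and the C–SiMe3 cap should survive the amine medium.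

Step 3
Reactants: 4 tert-butyldimethyl{4-[(trimethylsilyl)ethynyl]phenoxy}silane; 5 3-bromo-4-methoxybenzyl bromide
Product: 8 (Z)-5-(3-bromo-4-methoxybenzylidene)-4-[4-(tert-butyldimethylsilyloxy)phenyl]-3-(trimethylsilyl)furan-2(5H)-one, via arylacetylcobalt tetracarbonyl 6 (not isolated), via η3-lactonylcobalt tricarbonyl 7 (not isolated)
Conditions: 5, NaCo(CO)4 (1.1 equiv, from Co2(CO)8, Na/Hg, THF), CO (1 atm), THF, 0 °C, dark; then 4, 25 to 45 °C; then Cy2NEt (2 equiv), CO (1 atm), 25 °C
Reagents that add atoms: carbon monoxide, [C-]#[O+] (two molecules)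
Why: Proposed new method: Co(CO)4− displaces the benzylic bromide of 5 (the aryl C–Br bond does not react in the dark), CO migratory insertion gives 6, loss of one CO lets alkyne 4 bind and insert syn into the acyl–cobalt bond, a second CO insertion extends the vinylcobalt to an acylcobalt, and the ketone oxygen closes onto that acyl carbon to give 7. This ring closure is a five-membered O-acylation, 5-exo-trig at C2, so that C6–C5, C5–C4, C3–C2 and O1–C2 are all made in one flask. Cy2NEt, added only after 6 has been consumed so that it cannot strip the acidic α-protons of the acylcobalt, then removes one of the two benzylic C6 protons of 7, the cobalt fragment leaves as Co(CO)4− under CO, and the C5=C6 alkene of 8 is released. The closest known reaction type is the cobalt-carbonyl coupling of alkyl halides, CO and simple alkynes to 2,4-pentadieno-4-lactones, which has not been shown for a benzyl halide with an aryl(silyl)alkyne. The selectivity needed is regiochemical, since a terminal arylalkyne would take the acyl group at its CH end and put ring A on C3; the SiMe3 cap reverses this because the new C–C bond forms at the less crowded aryl-bearing carbon and cobalt settles on the α-silyl carbon, the bias known from Pauson–Khand reactions and Larock annulations of aryl(silyl)alkynes. No stereocentre is formed, and the Z alkene should result because the proton is lost from the rotamer in which ring B points towards O1 and away from ring A, which also leads to the more stable isomer.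

Step 4
Reactants: 8 (Z)-5-(3-bromo-4-methoxybenzylidene)-4-[4-(tert-butyldimethylsilyloxy)phenyl]-3-(trimethylsilyl)furan-2(5H)-one
Product: 9 (Z)-5-(3-bromo-4-methoxybenzylidene)-4-(4-hydroxyphenyl)furan-2(5H)-one
Conditions: TBAF (3 equiv), AcOH (3 equiv), THF, 0 to 23 °C
Reagents that add atoms: none
Why: In this fluoride-mediated desilylation the aryl silyl ether is cleaved first and the C3–Si bond of the α-silyl enoate then yields to protodesilylation, helped by the freed para-oxygen of ring A pushing electron density onto C3, while the acetic acid buffer supplies the protons and should keep the enol lactone, the Z alkene and the aryl bromide intact.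

Compound list
1 | 4-iodophenol | Oc1ccc(I)cc1 | starting material
2 | tert-butyl(4-iodophenoxy)dimethylsilane | CC(C)(C)[Si](C)(C)Oc1ccc(I)cc1 | intermediate
3 | ethynyltrimethylsilane | C#C[Si](C)(C)C | starting material
4 | tert-butyldimethyl{4-[(trimethylsilyl)ethynyl]phenoxy}silane | C[Si](C)(C)C#Cc1ccc(O[Si](C)(C)C(C)(C)C)cc1 | intermediate
5 | 3-bromo-4-methoxybenzyl bromide | COc1ccc(CBr)cc1Br | starting material
6 | [(3-bromo-4-methoxyphenyl)acetyl]cobalt tetracarbonyl (CO ligands drawn as Co=C=O) | COc1ccc(CC(=O)[Co](=C=O)(=C=O)(=C=O)=C=O)cc1Br | intermediate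
7 | tricarbonyl{η3-(C3,C4,C5)-5-(3-bromo-4-methoxybenzyl)-4-[4-(tert-butyldimethylsilyloxy)phenyl]-2-oxo-3-(trimethylsilyl)-2,5-dihydrofuranyl}cobalt, racemic (drawn as the σ-allyl form bonded at C5) | COc1ccc(CC2([Co](=C=O)(=C=O)=C=O)OC(=O)C([Si](C)(C)C)=C2c2ccc(O[Si](C)(C)C(C)(C)C)cc2)cc1Br | intermediate
8 | (Z)-5-(3-bromo-4-methoxybenzylidene)-4-[4-(tert-butyldimethylsilyloxy)phenyl]-3-(trimethylsilyl)furan-2(5H)-one | COc1ccc(/C=C2\OC(=O)C([Si](C)(C)C)=C2c2ccc(O[Si](C)(C)C(C)(C)C)cc2)cc1Br | intermediate
9 | (Z)-5-(3-bromo-4-methoxybenzylidene)-4-(4-hydroxyphenyl)furan-2(5H)-one | COc1ccc(/C=C2\OC(=O)C=C2c2ccc(O)cc2)cc1Br | target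

Total step count: 4 (the preparation of the NaCo(CO)4 solution is not counted). Longest linear sequence: 4 steps (1, 2, 4, 8, 9).

Steps most likely to fail

1. Step 3.
- **What may go wrong:** The hindered alkyne may insert too slowly, so that 6 decarbonylates and the benzyl fragment is lost to homocoupling or ketone formation. Insertion may also run in the opposite sense and place ring A on C3, or release from cobalt may stall.
- **Fallback:** This uses known chemistry, sets out from 2 and returns at 9. Miyaura borylation of 2 (B2pin2, PdCl2(dppf), KOAc, dioxane, 80 °C) should give tert-butyldimethyl[4-(4,4,5,5-tetramethyl-1,3,2-dioxaborolan-2-yl)phenoxy]silane F1. Suzuki coupling of this boronate with commercial 4-bromofuran-2(5H)-one (Pd(PPh3)4, K3PO4, dioxane/H2O, 70 °C) should give 4-[4-(tert-butyldimethylsilyloxy)phenyl]furan-2(5H)-one F2. TBSOTf and iPr2NEt in CH2Cl2 convert it into tert-butyl({4-[4-(tert-butyldimethylsilyloxy)phenyl]furan-2-yl}oxy)dimethylsilane F3. This silyloxyfuran adds through C5 to commercial 3-bromo-4-methoxybenzaldehyde in a vinylogous Mukaiyama aldol reaction to give 5-[(3-bromo-4-methoxyphenyl)(tert-butyldimethylsilyloxy)methyl]-4-[4-(tert-butyldimethylsilyloxy)phenyl]furan-2(5H)-one F4. DBU in the same flask eliminates silanol to give (Z)-5-(3-bromo-4-methoxybenzylidene)-4-[4-(tert-butyldimethylsilyloxy)phenyl]furan-2(5H)-one F5. TBAF/AcOH in THF then frees the phenol and delivers 9.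

2. Step 4.
- **What may go wrong:** The C3–Si bond may resist buffered fluoride. Longer exposure or unbuffered fluoride may open the enol lactone or scramble the alkene geometry.
- **Fallback:** This sets out from 8 and returns at 9. The two silicon groups are removed by different mechanisms in two stages. KHF2 in MeOH at 23 °C should cleave only the aryl silyl ether and give (Z)-5-(3-bromo-4-methoxybenzylidene)-4-(4-hydroxyphenyl)-3-(trimethylsilyl)furan-2(5H)-one F6. TFA in CH2Cl2 (0 to 23 °C) then effects electrophilic ipso-protodesilylation. Protonation at C3 gives a C4 cation stabilised by the β-silicon and by the para-hydroxyl of ring A, and loss of silicon gives 9.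

3. Step 2.
- **What may go wrong:** Copper-mediated oxidative dimerisation of 3 may erode the coupling. Loss of the SiMe3 cap in the amine medium, followed by a second arylation, would have the same effect.
- **Fallback:** This sets out from 2 and returns at 4. It is a Stille alkynylation with commercial trimethyl[(tributylstannyl)ethynyl]silane (Pd(PPh3)4, toluene, 90 °C). The preformed alkynylmetal is used without copper or base, and no new compound arises on the way (F0).

Further compounds
F1 | step 3 | tert-butyldimethyl[4-(4,4,5,5-tetramethyl-1,3,2-dioxaborolan-2-yl)phenoxy]silane | CC(C)(C)[Si](C)(C)Oc1ccc(B2OC(C)(C)C(C)(C)O2)cc1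
F2 | step 3 | 4-[4-(tert-butyldimethylsilyloxy)phenyl]furan-2(5H)-one | CC(C)(C)[Si](C)(C)Oc1ccc(C2=CC(=O)OC2)cc1
F3 | step 3 | tert-butyl({4-[4-(tert-butyldimethylsilyloxy)phenyl]furan-2-yl}oxy)dimethylsilane | CC(C)(C)[Si](C)(C)Oc1ccc(-c2coc(O[Si](C)(C)C(C)(C)C)c2)cc1
F4 | step 3 | 5-[(3-bromo-4-methoxyphenyl)(tert-butyldimethylsilyloxy)methyl]-4-[4-(tert-butyldimethylsilyloxy)phenyl]furan-2(5H)-one (racemic mixture of diastereomers) | COc1ccc(C(O[Si](C)(C)C(C)(C)C)C2OC(=O)C=C2c2ccc(O[Si](C)(C)C(C)(C)C)cc2)cc1Br
F5 | step 3 | (Z)-5-(3-bromo-4-methoxybenzylidene)-4-[4-(tert-butyldimethylsilyloxy)phenyl]furan-2(5H)-one | COc1ccc(/C=C2\OC(=O)C=C2c2ccc(O[Si](C)(C)C(C)(C)C)cc2)cc1Br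
F6 | step 4 | (Z)-5-(3-bromo-4-methoxybenzylidene)-4-(4-hydroxyphenyl)-3-(trimethylsilyl)furan-2(5H)-one | COc1ccc(/C=C2\OC(=O)C([Si](C)(C)C)=C2c2ccc(O)cc2)cc1Br
F0 | step 2 | none | none
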